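Ring A is a resorcinol: prenyl sits on C3', the carbon between the oxygen-bearing C2' and C4', and the acyl group on C1'. That pattern equals a cyclohexane-1,3-dione substituted at C2 and C4, so the route cuts the C1'–C(=O) bond. A lithium enolate of 2-prenylcyclohexane-1,3-dione, held as its mono-triisopropylsilyl enol ether (enone C6 is dione C4), acylates the N-methoxy-N-methylamide of tris-silylated (R)-danshensu; one operation joins both halves and completes the carbon skeleton, with the stereocentre bought from the chiral pool. A single dehydrogenation then aromatises ring A and fluoride strips all four silyl groups.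

Key step: step 6

Remarks on the chemistry
- Configuration: the carbinol carbon of the target is (R); (R)-danshensu has the same configuration and supplies it unchanged.
- Assumption: danshensu is used as the free acid; the commercial sodium salt would need one extra equivalent of acid in step 3.
- Precursor design: the dione enters the coupling as its mono-O-silyl enol ether and not as a free dione dianion. One equivalent of base then gives a single soluble carbon nucleophile, and oxygen and C2 are blocked. The later dehydrogenation has only one dicarbonyl carbon to functionalise, and the extra silyl group leaves in the last step.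
- Numbering: in the enol ether and its descendants C1 is the carbonyl, C2 bears prenyl, C3 bears the silyloxy group and C6 is the CH2 beside the carbonyl. C6 is C4 of the parent dione and becomes C1' of ring A.
- Abbreviations: TBS = tert-butyldimethylsilyl, TIPS = triisopropylsilyl, prenyl = 3-methylbut-2-en-1-yl.

Step 1
Reactants: 1 cyclohexane-1,3-dione; 2 prenyl bromide (1-bromo-3-methylbut-2-ene)
Product: 3 2-prenylcyclohexane-1,3-dione
Conditions: KOH (1.0 equiv), H2O, 0 °C to rt
Reagents that add atoms: none
Why: C-alkylation of the potassium enolate of a cyclic 1,3-dione by an allylic bromide (SN2) in water, where hydrogen bonding to the enolate oxygens steers the electrophile to C2, the only carbon flanked by both carbonyls.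

Step 2
Reactants: 3 2-prenylcyclohexane-1,3-dione
Product: 4 2-prenyl-3-(triisopropylsilyloxy)cyclohex-2-en-1-one
Conditions: TIPSOTf (1.05 equiv), Et3N, CH2Cl2, −78 to 0 °C
Reagents that add atoms: triisopropylsilyl trifluoromethanesulfonate, CC(C)[Si](C(C)C)(C(C)C)OS(=O)(=O)C(F)(F)F
Why: O-silylation of the acidic enol of a 1,3-dione should give the vinylogous silyl ester as a single isomer because the two oxygens of 3 are equivalent, and the bulky silyl group is chosen for hydrolytic stability.

Step 3
Reactants: 5 (R)-danshensu, (R)-3-(3,4-dihydroxyphenyl)-2-hydroxypropanoic acid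
Product: 6 methyl (R)-3-(3,4-dihydroxyphenyl)-2-hydroxypropanoate
Conditions: MeOH, H2SO4 (cat.), reflux, argon
Reagents that add atoms: methanol, CO
Why: Fischer esterification converts only the carboxylic acid, and the acidic medium neither enolises the stereocentre nor oxidises the catechol.

Step 4
Reactants: 6 methyl (R)-3-(3,4-dihydroxyphenyl)-2-hydroxypropanoate
Product: 7 methyl (R)-2-(TBS-oxy)-3-[3,4-bis(TBS-oxy)phenyl]propanoate
Conditions: TBSCl (3.6 equiv), imidazole, DMF, rt
Reagents that add atoms: tert-butyldimethylsilyl chloride, CC(C)(C)[Si](C)(C)Cl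
Why: Silyl ether formation with a silyl chloride and imidazole should cover both phenols and the secondary alcohol without touching the ester or the stereocentre.

Step 5
Reactants: 7 methyl (R)-2-(TBS-oxy)-3-[3,4-bis(TBS-oxy)phenyl]propanoate
Product: 8 (R)-2-(TBS-oxy)-3-[3,4-bis(TBS-oxy)phenyl]-N-methoxy-N-methylpropanamide
Conditions: MeNH(OMe)·HCl (1.5 equiv), iPrMgCl (3.0 equiv), THF, −20 to 0 °C
Reagents that add atoms: N,O-dimethylhydroxylamine hydrochloride, CNOC.Cl
Why: Aminolysis of the methyl ester by the chloromagnesium amide of N,O-dimethylhydroxylamine (Weinreb amide formation from an ester) runs below 0 °C, where the alpha-silyloxy ester is not enolised, so the (R) configuration is kept.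

Step 6
Reactants: 4 2-prenyl-3-(triisopropylsilyloxy)cyclohex-2-en-1-one (2.2 equiv); 8 (R)-2-(TBS-oxy)-3-[3,4-bis(TBS-oxy)phenyl]-N-methoxy-N-methylpropanamide
Product: 11 6-[(R)-2-(TBS-oxy)-3-(3,4-bis(TBS-oxy)phenyl)propanoyl]-2-prenyl-3-(triisopropylsilyloxy)cyclohex-2-en-1-one as C6 epimers equilibrating through the enol, via lithium dienolate 9 (not isolated), via lithium hemiaminal alkoxide 10 (not isolated)
Conditions: LiN(iPr)2 (2.1 equiv), THF, −78 °C; then 8 (1.0 equiv), −78 to 0 °C; sat. aq. NH4Cl
Reagents that add atoms: none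
Why: LiN(iPr)2 removes the kinetically most accessible proton of 4, the alpha' hydrogen on C6 beside the ketone, and the cross-conjugated dienolate 9 adds through C6 to the amide carbonyl of 8 to give the N-methoxy hemiaminal alkoxide 10, which is held as a five-membered lithium chelate and releases the ketone only on aqueous quench. The closest known reaction types are the alpha' functionalisation of vinylogous ester enolates (Stork–Danheiser enolate chemistry) and the Weinreb ketone synthesis with a ketone enolate as nucleophile, a Claisen-type acylation. No ring is closed. The only new stereocentre, ring C6, is left uncontrolled on purpose because it lies between two carbonyls, is enolised in 11 and becomes an sp2 carbon of ring A in step 7, while the (R) centre is not formed here but carried over from 5. The step needs C6 over C2, C4 and oxygen: the silyl group blocks O-acylation and ties C2 into a fully substituted enol ether carbon, and kinetic deprotonation at −78 °C chooses alpha' over gamma. The (R) centre should survive because the enolate is too weak a base for the alpha hydrogen of the silyloxy amide, no ketone exists before the quench, and 11 enolises toward C6 and not toward the side chain.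

Step 7
Reactants: 11 6-acyl-2-prenyl-3-(triisopropylsilyloxy)cyclohex-2-en-1-one
Product: 15 (R)-2-(TBS-oxy)-3-[3,4-bis(TBS-oxy)phenyl]-1-[2-hydroxy-3-prenyl-4-(triisopropylsilyloxy)phenyl]propan-1-one, via C6 phenylselenide 12 (not isolated), via selenoxide 13 (not isolated), via cyclohexa-2,5-dienone tautomer 14 (not isolated)
Conditions: PhSeCl (1.05 equiv), pyridine, CH2Cl2, 0 °C; aqueous wash; mCPBA (1.05 equiv), CH2Cl2, −78 °C; iPr2NH, −78 to 0 °C
Reagents that add atoms: none
Why: Alpha-selenenylation of the enolised beta-diketone at C6 (the only carbon of 11 between two carbonyls, C2 being locked in the enol ether), oxidation at selenium at a temperature where the prenyl alkene is inert, and selenoxide syn-elimination toward the C5 hydrogens should give dienone 14, whose tautomerisation to the phenol is driven by aromaticity and erases the C6 stereocentre.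

Step 8
Reactants: 15 tetrasilylated aryl ketone
Product: 16 (R)-1-(2,4-dihydroxy-3-prenylphenyl)-3-(3,4-dihydroxyphenyl)-2-hydroxypropan-1-one (the target)
Conditions: Bu4NF (6 equiv), AcOH (6 equiv), THF, 0 °C to rt, argon; work-up at pH 5
Reagents that add atoms: none
Why: Fluoride-induced desilylation should cleave the three aryl silyl ethers and the secondary alkyl silyl ether, while the acetic acid buffer keeps phenoxide and enolate concentrations low enough to spare the alpha-hydroxy ketone stereocentre and the catechol.

Compound list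
1 | cyclohexane-1,3-dione | O=C1CCCC(=O)C1 | starting material
2 | prenyl bromide (1-bromo-3-methylbut-2-ene) | CC(C)=CCBr | starting material
3 | 2-(3-methylbut-2-en-1-yl)cyclohexane-1,3-dione | CC(C)=CCC1C(=O)CCCC1=O | intermediate
4 | 2-(3-methylbut-2-en-1-yl)-3-(triisopropylsilyloxy)cyclohex-2-en-1-one | CC(C)=CCC1=C(O[Si](C(C)C)(C(C)C)C(C)C)CCCC1=O | intermediate
5 | (R)-danshensu, (R)-3-(3,4-dihydroxyphenyl)-2-hydroxypropanoic acid | O=C(O)[C@H](O)Cc1ccc(O)c(O)c1 | starting material
6 | methyl (R)-3-(3,4-dihydroxyphenyl)-2-hydroxypropanoate | COC(=O)[C@H](O)Cc1ccc(O)c(O)c1 | intermediate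
7 | methyl (R)-2-(tert-butyldimethylsilyloxy)-3-[3,4-bis(tert-butyldimethylsilyloxy)phenyl]propanoate | COC(=O)[C@H](O[Si](C)(C)C(C)(C)C)Cc1ccc(O[Si](C)(C)C(C)(C)C)c(O[Si](C)(C)C(C)(C)C)c1 | intermediate
8 | (R)-2-(tert-butyldimethylsilyloxy)-3-[3,4-bis(tert-butyldimethylsilyloxy)phenyl]-N-methoxy-N-methylpropanamide | CON(C)C(=O)[C@H](O[Si](C)(C)C(C)(C)C)Cc1ccc(O[Si](C)(C)C(C)(C)C)c(O[Si](C)(C)C(C)(C)C)c1 | intermediate
9 | lithium dienolate of 4 (O–Li on C1, double bonds C1=C6 and C2=C3) | CC(C)=CCC1=C(O[Si](C(C)C)(C(C)C)C(C)C)CCC=C1[O-].[Li+] | intermediate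
10 | lithium N-methoxy-N-methyl hemiaminal alkoxide, the tetrahedral adduct of C6 of 9 to the amide carbon of 8; side-chain centre as in 8, C6 and the hemiaminal carbon as mixtures | CC(C)=CCC1=C(O[Si](C(C)C)(C(C)C)C(C)C)CCC(C1=O)C([O-])(N(C)OC)[C@H](O[Si](C)(C)C(C)(C)C)Cc2ccc(O[Si](C)(C)C(C)(C)C)c(O[Si](C)(C)C(C)(C)C)c2.[Li+] | intermediate
11 | 6-[(R)-2-(tert-butyldimethylsilyloxy)-3-(3,4-bis(tert-butyldimethylsilyloxy)phenyl)propanoyl]-2-prenyl-3-(triisopropylsilyloxy)cyclohex-2-en-1-one, C6 epimers and enol forms | CC(C)=CCC1=C(O[Si](C(C)C)(C(C)C)C(C)C)CCC(C1=O)C(=O)[C@H](O[Si](C)(C)C(C)(C)C)Cc2ccc(O[Si](C)(C)C(C)(C)C)c(O[Si](C)(C)C(C)(C)C)c2 | intermediate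
12 | 6-phenylselanyl derivative of 11 (SePh and acyl both on C6) | CC(C)=CCC1=C(O[Si](C(C)C)(C(C)C)C(C)C)CCC([Se]c3ccccc3)(C1=O)C(=O)[C@H](O[Si](C)(C)C(C)(C)C)Cc2ccc(O[Si](C)(C)C(C)(C)C)c(O[Si](C)(C)C(C)(C)C)c2 | intermediate
13 | selenoxide of 12 | CC(C)=CCC1=C(O[Si](C(C)C)(C(C)C)C(C)C)CCC([Se](=O)c3ccccc3)(C1=O)C(=O)[C@H](O[Si](C)(C)C(C)(C)C)Cc2ccc(O[Si](C)(C)C(C)(C)C)c(O[Si](C)(C)C(C)(C)C)c2 | intermediate
14 | 6-acyl-2-prenyl-3-(triisopropylsilyloxy)cyclohexa-2,5-dien-1-one (C4 is CH2), keto tautomer of 15 | CC(C)=CCC1=C(O[Si](C(C)C)(C(C)C)C(C)C)CC=C(C1=O)C(=O)[C@H](O[Si](C)(C)C(C)(C)C)Cc2ccc(O[Si](C)(C)C(C)(C)C)c(O[Si](C)(C)C(C)(C)C)c2 | intermediate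
15 | (R)-2-(tert-butyldimethylsilyloxy)-3-[3,4-bis(tert-butyldimethylsilyloxy)phenyl]-1-[2-hydroxy-3-prenyl-4-(triisopropylsilyloxy)phenyl]propan-1-one | CC(C)=CCc1c(O[Si](C(C)C)(C(C)C)C(C)C)ccc(C(=O)[C@H](O[Si](C)(C)C(C)(C)C)Cc2ccc(O[Si](C)(C)C(C)(C)C)c(O[Si](C)(C)C(C)(C)C)c2)c1O | intermediate
16 | (R)-1-[2,4-dihydroxy-3-(3-methylbut-2-en-1-yl)phenyl]-3-(3,4-dihydroxyphenyl)-2-hydroxypropan-1-one | CC(C)=CCc1c(O)ccc(C(=O)[C@H](O)Cc2ccc(O)c(O)c2)c1O | target

Total step count: 8
Longest linear sequence: 6 steps (5 to 16 through steps 3, 4, 5, 6, 7 and 8)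

Steps most likely to fail

Step 6. The hindered secondary enolate may add too slowly to the alpha-branched amide, so that proton transfer between enolate and ketone, or base-induced loss of the N-methoxy group from the amide, takes over. The fallback delivers the acyl carbon at the aldehyde oxidation level. It sets out from 8, which would be reduced with iBu2AlH (THF, −78 °C) to (R)-2-(tert-butyldimethylsilyloxy)-3-[3,4-bis(tert-butyldimethylsilyloxy)phenyl]propanal F1, a much stronger electrophile that is used at once. Aldol addition of dienolate 9 (from 4 and LiN(iPr)2) at −78 °C would give the beta-hydroxy ketone 6-[1-hydroxy-2-(tert-butyldimethylsilyloxy)-3-aryl-propyl]-2-prenyl-3-(triisopropylsilyloxy)cyclohex-2-en-1-one F2 as a diastereomer mixture. Dess–Martin oxidation of its carbinol (NaHCO3-buffered CH2Cl2) removes the extra stereocentres and comes back to the route at 11.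

Step 7. The selenium electrophile may attack the prenyl double bond, or the enol silyl group may be lost early, which would open C2 to selenenylation. During the elimination the selenenic acid may also add back to the alkene. The fallback replaces the syn-elimination by halogenation and E2 elimination. It sets out from 11, which would be deprotonated with NaH (THF, 0 °C) so that only the enolate carbon is nucleophilic, and brominated with N-bromosuccinimide at −78 °C to the 6-bromo-6-acyl enone F3. Dehydrobromination with DBU (THF, 0 °C to rt) toward C5 and tautomerisation of dienone 14 come back to the route at 15.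

Step 8. Cleavage of the secondary silyl ether may lag behind that of the aryl silyl ethers. If the medium then drifts basic, the alpha-hydroxy ketone may enolise (loss of configuration, acyloin shift) and the free catechol may oxidise in air. The fallback separates the two kinds of silyl ether and avoids basic fluoride. It sets out from 15, which would be treated with KHF2 in MeOH at rt to remove only the three phenolic silyl groups and give (R)-2-(tert-butyldimethylsilyloxy)-1-(2,4-dihydroxy-3-prenylphenyl)-3-(3,4-dihydroxyphenyl)propan-1-one F4. The remaining alkyl silyl ether would then be cleaved with dilute aqueous HF in MeCN at 0 °C, acidic enough for the alkyl ether but too mild to cyclise the prenyl group onto the neighbouring phenol, which comes back to the route at 16.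

Further compounds
F1 | step 6 | (R)-2-(tert-butyldimethylsilyloxy)-3-[3,4-bis(tert-butyldimethylsilyloxy)phenyl]propanal | O=C[C@H](O[Si](C)(C)C(C)(C)C)Cc1ccc(O[Si](C)(C)C(C)(C)C)c(O[Si](C)(C)C(C)(C)C)c1
F2 | step 6 | 6-[1-hydroxy-2-(tert-butyldimethylsilyloxy)-3-(3,4-bis(tert-butyldimethylsilyloxy)phenyl)propyl]-2-prenyl-3-(triisopropylsilyloxy)cyclohex-2-en-1-one, (R) at the silyloxy carbon, carbinol and C6 centres as mixtures | CC(C)=CCC1=C(O[Si](C(C)C)(C(C)C)C(C)C)CCC(C1=O)C(O)[C@H](O[Si](C)(C)C(C)(C)C)Cc2ccc(O[Si](C)(C)C(C)(C)C)c(O[Si](C)(C)C(C)(C)C)c2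
F3 | step 7 | 6-bromo derivative of 11 (Br and acyl both on C6) | CC(C)=CCC1=C(O[Si](C(C)C)(C(C)C)C(C)C)CCC(Br)(C1=O)C(=O)[C@H](O[Si](C)(C)C(C)(C)C)Cc2ccc(O[Si](C)(C)C(C)(C)C)c(O[Si](C)(C)C(C)(C)C)c2
F4 | step 8 | (R)-2-(tert-butyldimethylsilyloxy)-1-(2,4-dihydroxy-3-prenylphenyl)-3-(3,4-dihydroxyphenyl)propan-1-one | CC(C)=CCc1c(O)ccc(C(=O)[C@H](O[Si](C)(C)C(C)(C)C)Cc2ccc(O)c(O)c2)c1O
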